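## Analysis of the target

Atom labels used below: C7–C8–C9 is the chain on ring A, C2 and C3 are the sp3 carbons of the dihydrofuran, and C9' is the hydroxymethyl carbon on C3.

- The target is a sesquineolignan of three aryl units. Ring A is a guaiacyl ring (free phenol, one methoxy group) carrying the chain C7(OH)–C8(OAr)–C9H2OH. Ring B is a syringyl-type ring whose phenolic oxygen is the ether oxygen on C8 and whose para carbon sits on C2 of a 2,3-dihydrobenzofuran. Ring C is the benzo ring of that bicycle, with a methoxy group next to the ring oxygen and a formyl group para to it.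
- There are four stereocentres in two pairs: C7/C8 are (7S,8R), the erythro arrangement of an open chain, and C2/C3 are (2R,3S), trans on the five-membered ring.
- The pairs are separated by the para-disubstituted ring B, so neither can steer the other and each needs its own source of absolute configuration.
- Sensitive groups: the para-hydroxybenzylic alcohol at C7 ionises to a quinone methide under acid or base and can epimerise; the aldehyde; and the C2–O bond, a benzylic aryl ether that can be hydrogenolysed.
- Two things make the synthesis hard. The C8–O bond joins a secondary carbon to a phenol flanked by two methoxy groups. The erythro relation lies in a freely rotating chain with no ring to relay configuration from C8 to C7.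
- The strategy rests on one feature: C7 is benzylic, para to the free phenol of ring A, and 1,3 to the oxygen on C9. Two-electron oxidation of ring A makes C7 the electrophilic end of a para-quinone methide, and an acyl group on O9 can reach it through a six-membered ring in which C8 dictates the geometry.

## Retrosynthetic reasoning

**From 31 back to 27 (protecting groups and tether).** No skeletal bond is cut. The aldehyde of 31 is carried as the dioxolane of 30 and freed last under acid mild enough for the para-hydroxybenzylic alcohol. Compound 30 is 29 without its two silyl groups, the 7,9-diol of 29 is the hydride-opened cyclic carbonate of 28, and 28 is 27 with the ring A phenol silylated. The order matters: a free phenol para to an acylated O7 expels that oxygen again, so the phenol is capped first. The carbonate is opened reductively because basic alcoholysis could strip the aryl silyl ether while O7 is still acylated.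

**C7–O bond of 27 (key disconnection).** Cutting the bond between C7 and the carbonate oxygen, and restoring a tert-butyl group on the carbonate, leads to the open-chain tert-butyl carbonate 25, which has no oxygen at C7. Forward, ring A of 25 is oxidised to the quinone methide 26, the carbonate carbonyl oxygen adds 1,6 to C7, ring A rearomatises and the tert-butyl group is lost. The cut is made here because C7 is the one stereocentre that no existing group can direct in the open chain; inside the six-membered ring its configuration is relayed from C8. The gain is one ring, one C–O bond and one stereocentre, and C7 never passes through a ketone or an unprotected benzylic alcohol.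

**From 25 back to 22 (functional group changes).** The phenol of 25 is released from the aryl silyl ether 24, the carbonate of 24 is placed on the primary alcohol 23, and 23 is the reduction product of ester 22. C8 is untouched.

**C8–O(ring B) bond of 22.** Cutting between C8 and the ether oxygen gives phenol 16 and hydroxy ester 21. Forward, a Mitsunobu substitution with inversion joins them. The ester next to C8 speeds displacement by the hindered phenol and suppresses participation by the neighbouring electron-rich ring. The gain is convergence, and C8 comes from the chiral pool instead of an asymmetric reaction on the assembled molecule.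

**Ring A–C7 bond of 21.** This cut gives the aryl Grignard reagent 20 (from bromide 18, from 17) and the glycidic ester 19. The forward reaction is a copper-catalysed opening at the unsubstituted epoxide carbon, which leaves the stereocentre of 19 untouched.

**From 16 back to 13.** Phenol 16 comes from benzyl ether 15 by hydrogenolysis, 15 is the silyl ether of alcohol 14, and 14 is the reduction product of ester 13. The ester of 13 allows C3 to be corrected before it becomes C9'.

**C2–C3 bond of 13.** This cut leads to diazo ester 11. Forward, a dirhodium carbene inserts into the benzylic ether C–H bond to give the cis ester 12, which is epimerised at C3 to 13. The bond is chosen because it forms the ring and both stereocentres from an achiral precursor under catalyst control, and the C3 ester lets thermodynamics set the trans relation.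

**From 11 to the starting materials.** Compound 11 arises by diazo transfer to arylacetate 10. Ester 10 comes from cross-coupling of aryl iodide 7 with the zinc enolate 9 made from 8. Iodide 7 is the acetal of 6, and 6 is the ether of 5 with bromide 4, which is made from 1 through 2 and 3.

## Alternatives that were turned down

**Alternative 1:** Alkoxycarbonylative cyclisation of a hydroxystilbene.
- Disconnection: the O–C2 and C3–C9' bonds, leading to 4-hydroxy-3-methoxy-5-[(E)-2-(3,5-dimethoxy-4-triisopropylsilyloxyphenyl)ethenyl]benzaldehyde A1.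
- Key step: divalent palladium activates the alkene, the ring C phenol adds to the carbon bearing ring B, and the C3–palladium bond inserts carbon monoxide and is cleaved by methanol to give the trans ester A2, methyl (2R,3R)-2-(3,5-dimethoxy-4-triisopropylsilyloxyphenyl)-5-formyl-7-methoxy-2,3-dihydrobenzofuran-3-carboxylate.
- For: A1 is one Heck coupling away from 5, so the bicycle with its C9' carbon would take about three steps, against eight here. The trans geometry follows from anti addition to the (E)-alkene and retentive insertion.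
- Against: the alkyl-palladium at C3 is benzylic and has a syn hydrogen on C2, so β-hydride elimination to the aromatic 2-arylbenzofuran competes with carbonylation. The oxypalladation is 5-endo. Absolute configuration would have to come from a ligand on a metal that sits on the face opposite the forming C–O bond.
- Comparison: it is clearly stronger on step economy for the bicycle. Its uncertainty is early, concerns absolute configuration that cannot be corrected later, and leaves C7/C8 unsolved. The chosen plan builds the bicycle by a known catalyst-controlled insertion and spends its one speculative step on C7, with a known fallback.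

**Alternative 2:** Aryl radical cyclisation with TEMPO capture.
- Disconnection: the C3a–C3 and C9'–O bonds, leading to the iodo allyl ether A3, 4-[(1R)-1-[4-(1,3-dioxolan-2-yl)-2-iodo-6-methoxyphenoxy]prop-2-en-1-yl]-2,6-dimethoxyphenyl pivalate.
- Key step: the aryl radical from the iodide adds 5-exo to the vinyl group and TEMPO caps the primary radical, giving A4, the (2R,3S)-3-[(2,2,6,6-tetramethylpiperidin-1-yloxy)methyl] dihydrobenzofuran pivalate.
- For: the C2 centre of A3 could be set in one enantioselective allylic etherification. Aryl radical 5-exo closure with nitroxide trapping is known, and the acetal and ester tolerate it.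
- Against: C3 is formed under kinetic control, where a trans preference from the chair-like transition state is usually only moderate. A CH2O–N group at C3 cannot be equilibrated afterwards. A3 is a benzylic, allylic aryl ether of an electron-rich ring and is prone to ionisation. The N–O bond needs a separate reductive cleavage.
- Comparison: it is shorter than the carbene route by a few steps and equal on absolute control of C2. It is weaker on the C2/C3 relation, which the chosen route settles by epimerisation of an ester. It does not address C7.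

**Alternative 3:** Ring B quinone methide closing the dihydrofuran.
- Disconnection: the O–C2 bond, leading to bisphenol A5, 4-hydroxy-3-[(2S)-1-(tert-butyldimethylsilyloxy)-3-(4-hydroxy-3,5-dimethoxyphenyl)propan-2-yl]-5-methoxybenzaldehyde.
- Key step: Ag2O oxidises the ring B phenol to a para-quinone methide at the future C2 and the ring C phenol adds 5-exo, giving A6, (2R,3S)-2-(4-hydroxy-3,5-dimethoxyphenyl)-3-(tert-butyldimethylsilyloxymethyl)-7-methoxy-2,3-dihydrobenzofuran-5-carbaldehyde.
- For: this uses the same logic as the chosen key step on a more favourable substrate. A 2,6-dimethoxy-4-alkylphenol has no free ortho position for radical coupling, a phenol is a far better nucleophile than a carbonate carbonyl, and the trans isomer is the thermodynamic one because the free para-phenol keeps the closure reversible. As a single step it is closer to precedent than the chosen key step, and A6 is the free-aldehyde analogue of 16.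
- Against: the stereocentre of A5 must first be made enantioselectively, so the sequence is no shorter. The ring C phenol is para to an aldehyde and weakly nucleophilic.
- Comparison: it is stronger on precedent and on cleanliness of the oxidation. It spends the quinone methide idea on C2, which is controllable by other means, and leaves C7 to unselective chemistry. The chosen strategy uses the same reactivity at C7, where making the chain temporarily cyclic creates the erythro selectivity that is otherwise missing.

Key step: step 18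

Assumption: the (S)-configured catalyst Rh2(S-PTTL)4 is written for step 8 on the understanding that it delivers the (2R) centre; if the sense of induction on this substrate is the opposite, the mirror-image catalyst is used and nothing else changes.

Abbreviations in names: TBS = tert-butyldimethylsilyl; ArO = the aryloxy group of 16, that is 4-[(2R,3S)-3-(TBS-oxymethyl)-5-(1,3-dioxolan-2-yl)-7-methoxy-2,3-dihydro-1-benzofuran-2-yl]-2,6-dimethoxyphenoxy.

## Route

Step 1
Reactants: 1 syringaldehyde (4-hydroxy-3,5-dimethoxybenzaldehyde)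
Product: 2 4-(benzyloxy)-3,5-dimethoxybenzaldehyde
Conditions: BnBr, K2CO3, DMF, 60 °C
Reagents that add atoms: benzyl bromide, BrCc1ccccc1
Why: Williamson etherification of an acidic para-formyl phenol; the benzyl group survives every step up to the dihydrobenzofuran and is then removed by hydrogenolysis.

Step 2
Reactants: 2 4-(benzyloxy)-3,5-dimethoxybenzaldehyde
Product: 3 [4-(benzyloxy)-3,5-dimethoxyphenyl]methanol
Conditions: NaBH4, MeOH/THF, 0 °C
Reagents that add atoms: none
Why: Borohydride reduction of an aryl aldehyde; no other reducible group is present.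

Step 3
Reactants: 3 [4-(benzyloxy)-3,5-dimethoxyphenyl]methanol
Product: 4 2-(benzyloxy)-5-(bromomethyl)-1,3-dimethoxybenzene
Conditions: PBr3, CH2Cl2, 0 °C
Reagents that add atoms: phosphorus tribromide, BrP(Br)Br
Why: Conversion of a benzylic alcohol into the bromide through its phosphite ester; the electron-rich bromide is used crude.

Step 4
Reactants: 4 2-(benzyloxy)-5-(bromomethyl)-1,3-dimethoxybenzene; 5 5-iodovanillin (4-hydroxy-3-iodo-5-methoxybenzaldehyde)
Product: 6 4-{[4-(benzyloxy)-3,5-dimethoxybenzyl]oxy}-3-iodo-5-methoxybenzaldehyde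
Conditions: K2CO3, DMF, rt
Reagents that add atoms: none
Why: Williamson etherification; the phenol of 5 is acidic (para-formyl, ortho-iodo) and the benzylic bromide is a reactive SN2 partner.

Step 5
Reactants: 6 4-{[4-(benzyloxy)-3,5-dimethoxybenzyl]oxy}-3-iodo-5-methoxybenzaldehyde
Product: 7 2-(4-{[4-(benzyloxy)-3,5-dimethoxybenzyl]oxy}-3-iodo-5-methoxyphenyl)-1,3-dioxolane
Conditions: TMSOCH2CH2OTMS, TMSOTf (2 mol %), CH2Cl2, −78 → −20 °C
Reagents that add atoms: 1,2-bis(trimethylsilyloxy)ethane, C[Si](C)(C)OCCO[Si](C)(C)C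
Why: Noyori acetalisation; low temperature and catalytic silyl triflate spare the acid-sensitive electron-rich benzylic ether, and the acetal keeps the aldehyde away from the zinc enolate, the carbene and the hydrides that follow.

Step 6
Reactants: 7 2-(4-{[4-(benzyloxy)-3,5-dimethoxybenzyl]oxy}-3-iodo-5-methoxyphenyl)-1,3-dioxolane; 8 methyl bromoacetate
Product: 10 methyl 2-[2-{[4-(benzyloxy)-3,5-dimethoxybenzyl]oxy}-5-(1,3-dioxolan-2-yl)-3-methoxyphenyl]acetate, via Reformatsky reagent 9 (not isolated)
Conditions: 8, Zn dust (TMSCl-activated), THF, rt; then 7, Pd2(dba)3 (1 mol %), XPhos (4 mol %), THF, 60 °C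
Reagents that add atoms: none
Why: Negishi-type coupling of a Reformatsky reagent with an aryl iodide (oxidative addition to zerovalent palladium, transmetallation of the zinc enolate, reductive elimination); the near-neutral conditions leave the acetal and both benzylic ethers intact.

Step 7
Reactants: 10 methyl 2-[2-{[4-(benzyloxy)-3,5-dimethoxybenzyl]oxy}-5-(1,3-dioxolan-2-yl)-3-methoxyphenyl]acetate
Product: 11 methyl 2-diazo-2-[2-{[4-(benzyloxy)-3,5-dimethoxybenzyl]oxy}-5-(1,3-dioxolan-2-yl)-3-methoxyphenyl]acetate
Conditions: p-ABSA, DBU, MeCN, 0 °C → rt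
Reagents that add atoms: 4-acetamidobenzenesulfonyl azide, CC(=O)Nc1ccc(cc1)S(=O)(=O)N=[N+]=[N-]
Why: Regitz diazo transfer to an arylacetate, the standard entry to aryldiazoacetates.

Step 8
Reactants: 11 methyl 2-diazo-2-[2-{[4-(benzyloxy)-3,5-dimethoxybenzyl]oxy}-5-(1,3-dioxolan-2-yl)-3-methoxyphenyl]acetate
Product: 13 methyl (2R,3R)-2-[4-(benzyloxy)-3,5-dimethoxyphenyl]-5-(1,3-dioxolan-2-yl)-7-methoxy-2,3-dihydro-1-benzofuran-3-carboxylate (trans), via cis ester 12 (not isolated)
Conditions: Rh2(S-PTTL)4 (dirhodium tetrakis[N-phthaloyl-(S)-tert-leucinate], 1 mol %), toluene, −60 °C; then NaOMe (0.3 equiv), MeOH, rt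
Reagents that add atoms: none
Why: Intramolecular dirhodium-carbene insertion into the benzylic ether C–H bond (known for aryldiazoacetates with an ortho benzyloxy group) closes the five-membered ring and sets C2 under control of the chiral carboxylate ligands, giving the cis ester 12. Catalytic methoxide then epimerises only C3, alpha to the ester, to the more stable trans ester; C2 cannot epimerise because ring B carries no free phenol.

Step 9
Reactants: 13 methyl (2R,3R)-2-[4-(benzyloxy)-3,5-dimethoxyphenyl]-5-(1,3-dioxolan-2-yl)-7-methoxy-2,3-dihydro-1-benzofuran-3-carboxylate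
Product: 14 [(2R,3S)-2-[4-(benzyloxy)-3,5-dimethoxyphenyl]-5-(1,3-dioxolan-2-yl)-7-methoxy-2,3-dihydro-1-benzofuran-3-yl]methanol
Conditions: LiAlH4, THF, 0 °C
Reagents that add atoms: none
Why: Hydride reduction of the ester to the C9' alcohol; acetal and benzyl ethers are inert, and C3 is no longer epimerisable afterwards (the descriptor changes to 3S only through the priority rules).

Step 10
Reactants: 14 [(2R,3S)-2-[4-(benzyloxy)-3,5-dimethoxyphenyl]-5-(1,3-dioxolan-2-yl)-7-methoxy-2,3-dihydro-1-benzofuran-3-yl]methanol
Product: 15 tert-butyl{[(2R,3S)-2-[4-(benzyloxy)-3,5-dimethoxyphenyl]-5-(1,3-dioxolan-2-yl)-7-methoxy-2,3-dihydro-1-benzofuran-3-yl]methoxy}dimethylsilane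
Conditions: TBSCl, imidazole, DMF, rt
Reagents that add atoms: tert-butyldimethylsilyl chloride, CC(C)(C)[Si](C)(C)Cl
Why: Silylation of a primary alcohol; the TBS ether is stable to every reagent up to the fluoride step near the end.

Step 11
Reactants: 15 tert-butyl{[(2R,3S)-2-[4-(benzyloxy)-3,5-dimethoxyphenyl]-5-(1,3-dioxolan-2-yl)-7-methoxy-2,3-dihydro-1-benzofuran-3-yl]methoxy}dimethylsilane
Product: 16 4-[(2R,3S)-3-(TBS-oxymethyl)-5-(1,3-dioxolan-2-yl)-7-methoxy-2,3-dihydro-1-benzofuran-2-yl]-2,6-dimethoxyphenol
Conditions: H2 (1 atm), 10% Pd/C, EtOAc, rt, stopped after one equivalent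
Reagents that add atoms: none
Why: Hydrogenolysis of a primary benzyl aryl ether, which should be faster than cleavage of the secondary, ring-held C2–O bond; the aprotic neutral solvent protects acetal and silyl ether.

Step 12
Reactants: 17 4-bromo-2-methoxyphenol
Product: 18 (4-bromo-2-methoxyphenoxy)(tert-butyl)dimethylsilane
Conditions: TBSCl, imidazole, DMF, rt
Reagents that add atoms: tert-butyldimethylsilyl chloride, CC(C)(C)[Si](C)(C)Cl
Why: Phenol silylation; the aryl TBS ether tolerates Grignard formation and can later be removed selectively beside an alkyl TBS ether.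

Step 13
Reactants: 18 (4-bromo-2-methoxyphenoxy)(tert-butyl)dimethylsilane; 19 methyl (2R)-oxirane-2-carboxylate (methyl (R)-glycidate)
Product: 21 methyl (2R)-3-(4-TBS-oxy-3-methoxyphenyl)-2-hydroxypropanoate, via aryl Grignard reagent 20 (not isolated)
Conditions: 18, Mg, THF, 50 °C; then CuBr·SMe2 (10 mol %), 19, THF, −40 → −20 °C
Reagents that add atoms: none
Why: Copper-catalysed SN2 opening of the glycidic ester at its unsubstituted carbon by the aryl Grignard reagent forms the ring A–C7 bond; the stereocentre of 19 is not involved and is carried over unchanged, and low temperature with copper keeps the ester from being attacked.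

Step 14
Reactants: 16 4-[(2R,3S)-3-(TBS-oxymethyl)-5-(1,3-dioxolan-2-yl)-7-methoxy-2,3-dihydro-1-benzofuran-2-yl]-2,6-dimethoxyphenol; 21 methyl (2R)-3-(4-TBS-oxy-3-methoxyphenyl)-2-hydroxypropanoate
Product: 22 methyl (2S)-2-(ArO)-3-(4-TBS-oxy-3-methoxyphenyl)propanoate
Conditions: PPh3, DIAD, toluene, 0 °C → rt
Reagents that add atoms: none
Why: Mitsunobu etherification: the oxyphosphonium of the alpha-hydroxy ester is displaced by the phenoxide in an SN2 step with inversion, which turns the (R) alcohol into the (S) aryl ether and so fixes C8. The adjacent ester accelerates displacement and disfavours participation by the neighbouring aryl ring.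

Step 15
Reactants: 22 methyl (2S)-2-(ArO)-3-(4-TBS-oxy-3-methoxyphenyl)propanoate
Product: 23 (2S)-2-(ArO)-3-(4-TBS-oxy-3-methoxyphenyl)propan-1-ol
Conditions: LiBH4, THF, 0 °C → rt
Reagents that add atoms: none
Why: Borohydride reduction of an activated alpha-aryloxy ester to the C9 alcohol; it is faster than enolisation, so C8 is kept, and silyl ethers and the acetal are inert.

Step 16
Reactants: 23 (2S)-2-(ArO)-3-(4-TBS-oxy-3-methoxyphenyl)propan-1-ol
Product: 24 tert-butyl (2S)-2-(ArO)-3-(4-TBS-oxy-3-methoxyphenyl)propyl carbonate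
Conditions: Boc2O, DMAP (0.1 equiv), MeCN, rt
Reagents that add atoms: di-tert-butyl dicarbonate, CC(C)(C)OC(=O)OC(=O)OC(C)(C)C
Why: DMAP-catalysed tert-butoxycarbonylation of the only free hydroxyl group installs the tether for the key step.

Step 17
Reactants: 24 tert-butyl (2S)-2-(ArO)-3-(4-TBS-oxy-3-methoxyphenyl)propyl carbonate
Product: 25 tert-butyl (2S)-2-(ArO)-3-(4-hydroxy-3-methoxyphenyl)propyl carbonate
Conditions: Cs2CO3 (0.5 equiv), DMF/H2O (10:1), rt
Reagents that add atoms: none
Why: Aryl silyl ethers are cleaved by mild aqueous carbonate far faster than alkyl silyl ethers because phenoxide is the better leaving group; the alkyl tert-butyl carbonate and the primary TBS ether should survive, and the phenoxide is harmless here because C7 carries no leaving group.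

Step 18
Reactants: 25 tert-butyl (2S)-2-(ArO)-3-(4-hydroxy-3-methoxyphenyl)propyl carbonate
Product: 27 (4S,5R)-5-(ArO)-4-(4-hydroxy-3-methoxyphenyl)-1,3-dioxan-2-one, via quinone methide 26 (not isolated)
Conditions: Ag2O (3 equiv), 4 Å MS, CH2Cl2, rt, dark; filter under argon; then Sc(OTf)3 (5 mol %), fresh 4 Å MS, −40 → 0 °C; pH 7 buffer
Reagents that add atoms: none
Why: Proposed new method: Ag2O takes two electrons and two protons from the only free phenol of 25 and dearomatises ring A to the para-quinone methide 26, in which C7 is the electrophilic terminus (known for 4-alkyl-2-methoxyphenols). Sc(OTf)3 then binds the quinone methide oxygen, the carbonyl oxygen of the O9 tert-butyl carbonate adds to C7, ring A rearomatises and the O-alkylated carbonate cation loses its tert-butyl group as isobutene, the released proton turning the catalyst over. The closest known reaction types are 1,6-addition of oxygen nucleophiles to such quinone methides and cyclisation of tert-butyl carbonates onto cationic carbon (as in iodocarbonate formation); their combination on an oxidatively generated quinone methide has not been shown. The one ring formed, the 1,3-dioxan-2-one, closes in the 6-exo-trig mode because the C7=C1 bond of the quinone methide lies outside it. The new stereocentre C7 is controlled by C8 through a chair-like transition state: H8 sits in the plane of the quinone methide to avoid allylic 1,3-strain, the C9 tether delivers the oxygen to the face on which C9 lies, and the C8 aryloxy group is then anti to the forming bond, so ring A and the aryloxy group end up trans-diequatorial, which is the erythro (7S,8R) series. If the closure reverses through re-ionisation of the para-hydroxybenzyl carbonate, the same trans isomer is expected to be favoured at equilibrium, so both modes of control point the same way. Chemoselectivity is secured because ring A has the only free phenol (ring B, the dihydrobenzofuran, the dioxolane and the silyl ether are inert to Ag2O), and capture by the tether ahead of water or a second molecule is secured by molecular sieves, dilution and the entropic advantage of the six-membered closure.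

Step 19
Reactants: 27 (4S,5R)-5-(ArO)-4-(4-hydroxy-3-methoxyphenyl)-1,3-dioxan-2-one
Product: 28 (4S,5R)-5-(ArO)-4-(4-TBS-oxy-3-methoxyphenyl)-1,3-dioxan-2-one
Conditions: MTBSTFA (1.5 equiv), MeCN, 0 °C → rt (crude 27 used at once)
Reagents that add atoms: N-(tert-butyldimethylsilyl)-N-methyltrifluoroacetamide, CN(C(=O)C(F)(F)F)[Si](C)(C)C(C)(C)C
Why: Silyl transfer from a neutral silylamide caps the phenol without added base, so the phenoxide that would expel the benzylic carbonate is not generated; once silylated, ring A can no longer push out the C7 oxygen.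

Step 20
Reactants: 28 (4S,5R)-5-(ArO)-4-(4-TBS-oxy-3-methoxyphenyl)-1,3-dioxan-2-one
Product: 29 (1S,2R)-2-(ArO)-1-(4-TBS-oxy-3-methoxyphenyl)propane-1,3-diol
Conditions: LiAlH4, THF, −20 → 0 °C; Rochelle salt work-up
Reagents that add atoms: none
Why: Hydride reduction of a cyclic carbonate to its diol attacks only the carbonyl carbon, so neither C–O bond at C7 or C9 is broken and the configuration is retained; the aryl silyl ether stays on throughout, which basic methanolysis could not guarantee.

Step 21
Reactants: 29 (1S,2R)-2-(ArO)-1-(4-TBS-oxy-3-methoxyphenyl)propane-1,3-diol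
Product: 30 (1S,2R)-2-{4-[(2R,3S)-5-(1,3-dioxolan-2-yl)-3-(hydroxymethyl)-7-methoxy-2,3-dihydro-1-benzofuran-2-yl]-2,6-dimethoxyphenoxy}-1-(4-hydroxy-3-methoxyphenyl)propane-1,3-diol
Conditions: Bu4NF, AcOH (1:1), THF, 0 °C → rt
Reagents that add atoms: none
Why: Fluoride cleaves both the aryl and the primary alkyl silyl ether; buffering with acetic acid keeps the liberated para-hydroxybenzylic alcohol away from strongly basic conditions.

Step 22
Reactants: 30 (1S,2R)-2-{4-[(2R,3S)-5-(1,3-dioxolan-2-yl)-3-(hydroxymethyl)-7-methoxy-2,3-dihydro-1-benzofuran-2-yl]-2,6-dimethoxyphenoxy}-1-(4-hydroxy-3-methoxyphenyl)propane-1,3-diol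
Product: 31 (2R,3S)-2-(4-{[(1S,2R)-1,3-dihydroxy-1-(4-hydroxy-3-methoxyphenyl)propan-2-yl]oxy}-3,5-dimethoxyphenyl)-3-(hydroxymethyl)-7-methoxy-2,3-dihydro-1-benzofuran-5-carbaldehyde (target)
Conditions: PPTS (0.3 equiv), THF/H2O (4:1), rt → 40 °C
Reagents that add atoms: water, O
Why: Acetal hydrolysis; the dioxolane of a para-alkoxy benzaldehyde ionises easily, so a weak acid suffices and the para-hydroxybenzylic alcohol at C7 should not ionise or epimerise.

## Compound list

1 | syringaldehyde | COc1cc(C=O)cc(OC)c1O | starting material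
2 | 4-(benzyloxy)-3,5-dimethoxybenzaldehyde | COc1cc(C=O)cc(OC)c1OCc2ccccc2 | intermediate
3 | [4-(benzyloxy)-3,5-dimethoxyphenyl]methanol | COc1cc(CO)cc(OC)c1OCc2ccccc2 | intermediate
4 | 2-(benzyloxy)-5-(bromomethyl)-1,3-dimethoxybenzene | COc1cc(CBr)cc(OC)c1OCc2ccccc2 | intermediate
5 | 5-iodovanillin | COc1cc(C=O)cc(I)c1O | starting material
6 | 4-{[4-(benzyloxy)-3,5-dimethoxybenzyl]oxy}-3-iodo-5-methoxybenzaldehyde | COc1cc(C=O)cc(I)c1OCc2cc(OC)c(OCc3ccccc3)c(OC)c2 | intermediate
7 | 2-(4-{[4-(benzyloxy)-3,5-dimethoxybenzyl]oxy}-3-iodo-5-methoxyphenyl)-1,3-dioxolane | COc1cc(C2OCCO2)cc(I)c1OCc3cc(OC)c(OCc4ccccc4)c(OC)c3 | intermediate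
8 | methyl bromoacetate | COC(=O)CBr | starting material
9 | bromo(2-methoxy-2-oxoethyl)zinc (Reformatsky reagent) | COC(=O)C[Zn]Br | intermediate
10 | methyl 2-[2-{[4-(benzyloxy)-3,5-dimethoxybenzyl]oxy}-5-(1,3-dioxolan-2-yl)-3-methoxyphenyl]acetate | COC(=O)Cc1cc(C2OCCO2)cc(OC)c1OCc3cc(OC)c(OCc4ccccc4)c(OC)c3 | intermediate
11 | methyl 2-diazo-2-[2-{[4-(benzyloxy)-3,5-dimethoxybenzyl]oxy}-5-(1,3-dioxolan-2-yl)-3-methoxyphenyl]acetate | COC(=O)C(=[N+]=[N-])c1cc(C2OCCO2)cc(OC)c1OCc3cc(OC)c(OCc4ccccc4)c(OC)c3 | intermediate
12 | methyl (2R,3S)-2-[4-(benzyloxy)-3,5-dimethoxyphenyl]-5-(1,3-dioxolan-2-yl)-7-methoxy-2,3-dihydro-1-benzofuran-3-carboxylate (cis) | COc1cc([C@@H]2Oc3c(OC)cc(C4OCCO4)cc3[C@@H]2C(=O)OC)cc(OC)c1OCc5ccccc5 | intermediate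
13 | methyl (2R,3R)-2-[4-(benzyloxy)-3,5-dimethoxyphenyl]-5-(1,3-dioxolan-2-yl)-7-methoxy-2,3-dihydro-1-benzofuran-3-carboxylate (trans) | COc1cc([C@@H]2Oc3c(OC)cc(C4OCCO4)cc3[C@H]2C(=O)OC)cc(OC)c1OCc5ccccc5 | intermediate
14 | [(2R,3S)-2-[4-(benzyloxy)-3,5-dimethoxyphenyl]-5-(1,3-dioxolan-2-yl)-7-methoxy-2,3-dihydro-1-benzofuran-3-yl]methanol | COc1cc([C@@H]2Oc3c(OC)cc(C4OCCO4)cc3[C@H]2CO)cc(OC)c1OCc5ccccc5 | intermediate
15 | TBS ether of 14 | COc1cc([C@@H]2Oc3c(OC)cc(C4OCCO4)cc3[C@H]2CO[Si](C)(C)C(C)(C)C)cc(OC)c1OCc5ccccc5 | intermediate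
16 | 4-[(2R,3S)-3-(TBS-oxymethyl)-5-(1,3-dioxolan-2-yl)-7-methoxy-2,3-dihydro-1-benzofuran-2-yl]-2,6-dimethoxyphenol | COc1cc([C@@H]2Oc3c(OC)cc(C4OCCO4)cc3[C@H]2CO[Si](C)(C)C(C)(C)C)cc(OC)c1O | intermediate
17 | 4-bromo-2-methoxyphenol | COc1cc(Br)ccc1O | starting material
18 | (4-bromo-2-methoxyphenoxy)(tert-butyl)dimethylsilane | COc1cc(Br)ccc1O[Si](C)(C)C(C)(C)C | intermediate
19 | methyl (2R)-oxirane-2-carboxylate | COC(=O)[C@H]1CO1 | starting material
20 | (4-TBS-oxy-3-methoxyphenyl)magnesium bromide | COc1cc([Mg]Br)ccc1O[Si](C)(C)C(C)(C)C | intermediate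
21 | methyl (2R)-3-(4-TBS-oxy-3-methoxyphenyl)-2-hydroxypropanoate | COc1cc(C[C@H](C(=O)OC)O)ccc1O[Si](C)(C)C(C)(C)C | intermediate
22 | methyl (2S)-2-(ArO)-3-(4-TBS-oxy-3-methoxyphenyl)propanoate | COc1cc(C[C@@H](C(=O)OC)Oc2c(OC)cc([C@@H]3Oc4c(OC)cc(C5OCCO5)cc4[C@H]3CO[Si](C)(C)C(C)(C)C)cc2OC)ccc1O[Si](C)(C)C(C)(C)C | intermediate
23 | (2S)-2-(ArO)-3-(4-TBS-oxy-3-methoxyphenyl)propan-1-ol | COc1cc(C[C@@H](CO)Oc2c(OC)cc([C@@H]3Oc4c(OC)cc(C5OCCO5)cc4[C@H]3CO[Si](C)(C)C(C)(C)C)cc2OC)ccc1O[Si](C)(C)C(C)(C)C | intermediate
24 | tert-butyl (2S)-2-(ArO)-3-(4-TBS-oxy-3-methoxyphenyl)propyl carbonate | COc1cc(C[C@@H](COC(=O)OC(C)(C)C)Oc2c(OC)cc([C@@H]3Oc4c(OC)cc(C5OCCO5)cc4[C@H]3CO[Si](C)(C)C(C)(C)C)cc2OC)ccc1O[Si](C)(C)C(C)(C)C | intermediate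
25 | tert-butyl (2S)-2-(ArO)-3-(4-hydroxy-3-methoxyphenyl)propyl carbonate | COc1cc(C[C@@H](COC(=O)OC(C)(C)C)Oc2c(OC)cc([C@@H]3Oc4c(OC)cc(C5OCCO5)cc4[C@H]3CO[Si](C)(C)C(C)(C)C)cc2OC)ccc1O | intermediate
26 | tert-butyl (2S)-2-(ArO)-3-(3-methoxy-4-oxocyclohexa-2,5-dien-1-ylidene)propyl carbonate (quinone methide) | COC1=CC(=C[C@@H](COC(=O)OC(C)(C)C)Oc2c(OC)cc([C@@H]3Oc4c(OC)cc(C5OCCO5)cc4[C@H]3CO[Si](C)(C)C(C)(C)C)cc2OC)C=CC1=O | intermediate
27 | (4S,5R)-5-(ArO)-4-(4-hydroxy-3-methoxyphenyl)-1,3-dioxan-2-one | COc1cc([C@@H]2OC(=O)OC[C@H]2Oc3c(OC)cc([C@@H]4Oc5c(OC)cc(C6OCCO6)cc5[C@H]4CO[Si](C)(C)C(C)(C)C)cc3OC)ccc1O | intermediate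
28 | (4S,5R)-5-(ArO)-4-(4-TBS-oxy-3-methoxyphenyl)-1,3-dioxan-2-one | COc1cc([C@@H]2OC(=O)OC[C@H]2Oc3c(OC)cc([C@@H]4Oc5c(OC)cc(C6OCCO6)cc5[C@H]4CO[Si](C)(C)C(C)(C)C)cc3OC)ccc1O[Si](C)(C)C(C)(C)C | intermediate
29 | (1S,2R)-2-(ArO)-1-(4-TBS-oxy-3-methoxyphenyl)propane-1,3-diol | COc1cc([C@H](O)[C@@H](CO)Oc2c(OC)cc([C@@H]3Oc4c(OC)cc(C5OCCO5)cc4[C@H]3CO[Si](C)(C)C(C)(C)C)cc2OC)ccc1O[Si](C)(C)C(C)(C)C | intermediate
30 | dioxolane of the target (all hydroxyl groups free) | COc1cc([C@H](O)[C@@H](CO)Oc2c(OC)cc([C@@H]3Oc4c(OC)cc(C5OCCO5)cc4[C@H]3CO)cc2OC)ccc1O | intermediate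
31 | (2R,3S)-2-(4-{[(1S,2R)-1,3-dihydroxy-1-(4-hydroxy-3-methoxyphenyl)propan-2-yl]oxy}-3,5-dimethoxyphenyl)-3-(hydroxymethyl)-7-methoxy-2,3-dihydro-1-benzofuran-5-carbaldehyde | COc1cc([C@H](O)[C@@H](CO)Oc2c(OC)cc([C@@H]3Oc4c(OC)cc(C=O)cc4[C@H]3CO)cc2OC)ccc1O | target

## Step count and least certain steps

Total: 22 steps. Longest linear sequence: 20 steps (steps 1–11, then 14–22); steps 12 and 13 form a two-step side branch.

**Step 18 (key step).**
- What may go wrong: one-electron phenoxyl coupling at the unsubstituted ortho position of ring A instead of clean two-electron oxidation; tautomerisation of the quinone methide to the C7=C8 enol ether; capture by residual water ahead of the weakly nucleophilic carbonyl oxygen; re-ionisation of the para-hydroxybenzyl carbonate followed by irreversible loss of carbon dioxide; incomplete facial selectivity.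
- Fallback (known chemistry, intermolecular instead of tethered capture): it sets out from 23. The aryl silyl ether is removed with Cs2CO3 in DMF/H2O to give 4-[(2S)-2-(ArO)-3-hydroxypropyl]-2-methoxyphenol F1. Ag2O in CH2Cl2 converts it into the quinone methide F2. Water in buffered aqueous THF (about pH 5) then adds to C7 to give the erythro triol (1S,2R)-2-(ArO)-1-(4-hydroxy-3-methoxyphenyl)propane-1,3-diol F3 together with its threo C7 epimer F4, which is removed by chromatography. Addition is substrate-controlled only; the erythro isomer is expected to predominate with a 2,6-dimethoxyphenyl ether. Bu4NF then converts F3 into 30, where the route is rejoined.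

**Step 19.**
- What may go wrong: 1,6-elimination of the carbonate from the free phenol of 27 before the silyl group is on, which destroys the C7 stereocentre.
- Fallback (acid-installed, base-stable cap): it sets out from 27. Dihydropyran with catalytic PPTS in CH2Cl2, with no base, gives the tetrahydropyranyl ether of the cyclic carbonate F5. Because this cap is inert to base, K2CO3 in MeOH opens the carbonate to the 7,9-diol F6. Bu4NF removes the C9' silyl group to give triol F7. The final PPTS/aqueous THF treatment cleaves the tetrahydropyranyl ether and the dioxolane together and returns to the route at 31.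

**Step 14.**
- What may go wrong: slow substitution by the di-ortho-substituted phenol, which would allow elimination of the activated hydroxy ester to the cinnamate or alkylation of the reduced azodicarboxylate.
- Fallback (preformed leaving group and fully ionised nucleophile): it sets out from 21. Tf2O with 2,6-lutidine at −78 °C gives the triflate methyl (2R)-3-(4-TBS-oxy-3-methoxyphenyl)-2-(trifluoromethanesulfonyloxy)propanoate F8. The caesium phenoxide of 16 (Cs2CO3, MeCN, −20 °C) displaces it with inversion, returning to the route at 22.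

**Step 8.**
- What may go wrong: insufficient or reversed enantioface discrimination on this trioxygenated substrate, or carbene dimerisation at the low temperature needed for selectivity.
- Fallback (auxiliary control in place of catalyst control alone): it sets out from 10. LiOH gives the arylacetic acid F9. Carbodiimide coupling with one enantiomer of 2-hydroxy-1-(pyrrolidin-1-yl)propan-1-one gives the lactamide ester F10. Diazo transfer (p-ABSA, DBU) gives the diazo ester F11. Insertion with Rh2(DOSP)4, with auxiliary and catalyst antipodes paired for the (2R) series, gives the dihydrobenzofuran lactamide ester F12. NaOMe in MeOH exchanges the auxiliary for methoxide and equilibrates C3, returning to the route at 13.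

## Further compounds

F1 | step 18 | 4-[(2S)-2-(ArO)-3-hydroxypropyl]-2-methoxyphenol | COc1cc(C[C@@H](CO)Oc2c(OC)cc([C@@H]3Oc4c(OC)cc(C5OCCO5)cc4[C@H]3CO[Si](C)(C)C(C)(C)C)cc2OC)ccc1O
F2 | step 18 | 4-[(2S)-2-(ArO)-3-hydroxypropylidene]-2-methoxycyclohexa-2,5-dien-1-one (quinone methide) | COC1=CC(=C[C@@H](CO)Oc2c(OC)cc([C@@H]3Oc4c(OC)cc(C5OCCO5)cc4[C@H]3CO[Si](C)(C)C(C)(C)C)cc2OC)C=CC1=O
F3 | step 18 | (1S,2R)-2-(ArO)-1-(4-hydroxy-3-methoxyphenyl)propane-1,3-diol (erythro) | COc1cc([C@H](O)[C@@H](CO)Oc2c(OC)cc([C@@H]3Oc4c(OC)cc(C5OCCO5)cc4[C@H]3CO[Si](C)(C)C(C)(C)C)cc2OC)ccc1O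
F4 | step 18 | (1R,2R)-2-(ArO)-1-(4-hydroxy-3-methoxyphenyl)propane-1,3-diol (threo) | COc1cc([C@@H](O)[C@@H](CO)Oc2c(OC)cc([C@@H]3Oc4c(OC)cc(C5OCCO5)cc4[C@H]3CO[Si](C)(C)C(C)(C)C)cc2OC)ccc1O
F5 | step 19 | (4S,5R)-5-(ArO)-4-[3-methoxy-4-(tetrahydro-2H-pyran-2-yloxy)phenyl]-1,3-dioxan-2-one | COc1cc([C@@H]2OC(=O)OC[C@H]2Oc3c(OC)cc([C@@H]4Oc5c(OC)cc(C6OCCO6)cc5[C@H]4CO[Si](C)(C)C(C)(C)C)cc3OC)ccc1OC7CCCCO7
F6 | step 19 | (1S,2R)-2-(ArO)-1-[3-methoxy-4-(tetrahydro-2H-pyran-2-yloxy)phenyl]propane-1,3-diol | COc1cc([C@H](O)[C@@H](CO)Oc2c(OC)cc([C@@H]3Oc4c(OC)cc(C5OCCO5)cc4[C@H]3CO[Si](C)(C)C(C)(C)C)cc2OC)ccc1OC6CCCCO6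
F7 | step 19 | tetrahydropyranyl ether of 30 at the ring A phenol | COc1cc([C@H](O)[C@@H](CO)Oc2c(OC)cc([C@@H]3Oc4c(OC)cc(C5OCCO5)cc4[C@H]3CO)cc2OC)ccc1OC6CCCCO6
F8 | step 14 | methyl (2R)-3-(4-TBS-oxy-3-methoxyphenyl)-2-(trifluoromethanesulfonyloxy)propanoate | COc1cc(C[C@H](C(=O)OC)OS(=O)(=O)C(F)(F)F)ccc1O[Si](C)(C)C(C)(C)C
F9 | step 8 | 2-[2-{[4-(benzyloxy)-3,5-dimethoxybenzyl]oxy}-5-(1,3-dioxolan-2-yl)-3-methoxyphenyl]acetic acid | OC(=O)Cc1cc(C2OCCO2)cc(OC)c1OCc3cc(OC)c(OCc4ccccc4)c(OC)c3
F10 | step 8 | 1-oxo-1-(pyrrolidin-1-yl)propan-2-yl ester of F9 (auxiliary stereochemistry not shown in F10–F12) | CC(OC(=O)Cc1cc(C2OCCO2)cc(OC)c1OCc3cc(OC)c(OCc4ccccc4)c(OC)c3)C(=O)N5CCCC5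
F11 | step 8 | alpha-diazo derivative of F10 | CC(OC(=O)C(=[N+]=[N-])c1cc(C2OCCO2)cc(OC)c1OCc3cc(OC)c(OCc4ccccc4)c(OC)c3)C(=O)N5CCCC5
F12 | step 8 | 1-oxo-1-(pyrrolidin-1-yl)propan-2-yl (2R)-2-[4-(benzyloxy)-3,5-dimethoxyphenyl]-5-(1,3-dioxolan-2-yl)-7-methoxy-2,3-dihydro-1-benzofuran-3-carboxylate (C3 not fixed) | COc1cc([C@@H]2Oc3c(OC)cc(C4OCCO4)cc3C2C(=O)OC(C)C(=O)N6CCCC6)cc(OC)c1OCc5ccccc5
A1 | alternative 1 | 4-hydroxy-3-methoxy-5-[(E)-2-(3,5-dimethoxy-4-triisopropylsilyloxyphenyl)ethenyl]benzaldehyde | COc1cc(C=O)cc(/C=C/c2cc(OC)c(O[Si](C(C)C)(C(C)C)C(C)C)c(OC)c2)c1O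
A2 | alternative 1 | methyl (2R,3R)-2-(3,5-dimethoxy-4-triisopropylsilyloxyphenyl)-5-formyl-7-methoxy-2,3-dihydrobenzofuran-3-carboxylate | COc1cc([C@@H]2Oc3c(OC)cc(C=O)cc3[C@H]2C(=O)OC)cc(OC)c1O[Si](C(C)C)(C(C)C)C(C)C
A3 | alternative 2 | 4-[(1R)-1-[4-(1,3-dioxolan-2-yl)-2-iodo-6-methoxyphenoxy]prop-2-en-1-yl]-2,6-dimethoxyphenyl pivalate | CC(C)(C)C(=O)Oc1c(OC)cc([C@@H](C=C)Oc2c(OC)cc(C3OCCO3)cc2I)cc1OC
A4 | alternative 2 | 4-[(2R,3S)-5-(1,3-dioxolan-2-yl)-7-methoxy-3-[(2,2,6,6-tetramethylpiperidin-1-yloxy)methyl]-2,3-dihydrobenzofuran-2-yl]-2,6-dimethoxyphenyl pivalate | CC(C)(C)C(=O)Oc1c(OC)cc([C@@H]2Oc3c(OC)cc(C4OCCO4)cc3[C@H]2CON5C(C)(C)CCCC5(C)C)cc1OC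
A5 | alternative 3 | 4-hydroxy-3-[(2S)-1-(tert-butyldimethylsilyloxy)-3-(4-hydroxy-3,5-dimethoxyphenyl)propan-2-yl]-5-methoxybenzaldehyde | COc1cc(C[C@H](CO[Si](C)(C)C(C)(C)C)c2cc(C=O)cc(OC)c2O)cc(OC)c1O
A6 | alternative 3 | (2R,3S)-2-(4-hydroxy-3,5-dimethoxyphenyl)-3-(tert-butyldimethylsilyloxymethyl)-7-methoxy-2,3-dihydrobenzofuran-5-carbaldehyde | COc1cc([C@@H]2Oc3c(OC)cc(C=O)cc3[C@H]2CO[Si](C)(C)C(C)(C)C)cc(OC)c1O
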